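(Its constants were drawn at random within sensible limits, and the outcome is calculated.)

Comparing four ways of running one flask comes down to comparing how old the target is when it is read.

    target → over-reaction product (k1 = 7.6 × 10⁻⁴ min⁻¹)
    second substrate + reagent → second product (k2 = 1.4 M⁻¹ min⁻¹)
    2 second substrate → self-condensation product (k3 = 0.24 M⁻¹ min⁻¹)
    starting material + reagent → target (k4 = 0.47 M⁻¹ min⁻¹)

| setting | dawn | spring | winter | midnight |
|---|---|---|---|---|
| starting material | 20 mM | 20 mM | 20 mM (fed, over 25.0 min) | 20 mM |
| reagent | 1.10 equiv | 1.10 equiv | 1.10 equiv | 1.10 equiv (fed, over 25.0 min) |
| second substrate | 1.00 equiv | 1.00 equiv | 1.00 equiv | 1.00 equiv |
| time | 50 min |  | 50 min | 50 min |
| remark | a closed flask charged with all of it at once and left for 50 min | one stirred flow tank at steady state, fed with the mixture as stated, mean residence time 50 min | all but starting material at the start; starting material goes in evenly over 25.0 min, the run ends at 50 min | a stirred flask in which reagent is dosed at a steady rate over 25.0 min without added volume, worked up at 50 min |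

- a step written with two of one species runs at k times the square of its concentration and takes two of it each time
- the stated concentrations are those of everything mixed, before any reaction; amounts are the same in each set-up
- the feed brings no volume worth counting
- run time (dawn): 50 min

- the set-up with the highest share of target in all that became target or over-reaction product, at the outlet or at the end ("none" if the first two lie within 2 percentage points) (dawn / spring / winter / midnight / none)
- share of target in all that became target or over-reaction product, at the outlet or at the end, dawn
- share of target in all that became target or over-reaction product, at the outlet or at the end, spring
- share of target in all that became target or over-reaction product, at the outlet or at the end, winter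
- share of target in all that became target or over-reaction product, at the outlet or at the end, midnight

A share of 100 % is the zero of the scale: target read the moment it forms. Target leaves by a first-order step, so its clock is the lifetime of target, the inverse of that step's rate constant:

L = 21.9 h

This is far longer than the run. With m the mean age of target at the reading, the lost share is m/L while m stays small against L, however much target has formed.

The spring tank can be reckoned in two ways. A balance on over-reaction product at steady state gives the first, and the mean age of what leaves, equal to the residence time τ, gives the second:

balance: L/(L + τ) = 96.3 %
mean age: 1 − τ/L = 96.2 %

The second line is the first expanded for small τ/L, so their closeness is no check; the balance gives the figure for spring.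

The dawn flask can also be reckoned in two ways. If making were even, m would be the midpoint of the run:

m = 25.0 min, share 98.1 %

But reagent is also taken by second substrate, and faster than by starting material. With nearly equal charges, reagent falls roughly as θ/(θ + t), where t is time and θ is the inverse of the second-step rate constant times the charge:

θ = 35.7 min

Weighting the making by this curve, with starting material held steady, makes target earlier and older:

m = 28.6 min, share 97.8 %

The two ways part, and even making is the one that cheats, so the second figure stands.

Winter and midnight hold making back during the dose, so their target should be younger than dawn's. This reckoning gives them no figures. As a young extreme for both, making that rises in a straight line from nothing over the whole run gives: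

m = 16.7 min, share 98.7 %

That stands 0.90 percentage points above the dawn figure, less than the margin of 2 points, so the expected call is none.

The forecast gives 97.3 % for dawn, below the figure here, with 96.3 % for spring, 98.3 % for winter, 98.3 % for midnight and the call none, holding that “each share depends only on how long the target sits after forming”.

The simulation gives 97.7 % for dawn, 96.3 % for spring, 98.3 % for winter and 98.3 % for midnight, so the call is none. Dawn's share reads as a mean age of 30.2 min. The early hour of the reading helps hold midnight's share up: read at 500 min, that flask gives 73.3 % against 98.3 %. Midnight read at 3.0 h holds 3.47 % of over-reaction product and a share of 91.3 %, which through L reads as a mean age of 114 min.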